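**Retrosynthetic overview**
- Glycyrdione A is traced back to its bis(O-prenyl) isomer. Both aryl–prenyl C–C bonds (C5 of ring A, C3' of ring B) come from a double [1,3] O→C prenyl shift in the last step.
- The bis(O-prenyl) β-diketone is traced back to an aryl ester (retro-Baker–Venkataraman). The key fragment-joining bond is the ester C–O bond between O-2 of ring A and the acyl carbon of ring B.
- The ester comes from a 4-O-prenyl resacetophenone and 4-(prenyloxy)benzoic acid. Each of these comes from a cheap phenol and prenyl bromide through an aryl ether C–O bond.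
- All three intermolecular unions are therefore C–O bonds. Every new C–C bond arises from an intramolecular O→C migration.
- No ring is formed. Ring A is bought as 2,4-dihydroxyacetophenone and ring B as methyl 4-hydroxybenzoate.

Assumption: the target SMILES has no stereocentre and no stereogenic double bond, so the compound is achiral and needs no enantiocontrol. It is drawn as the diketo tautomer of a largely enolised β-diketone.

**Step 1**
Reactants: 1 2,4-dihydroxyacetophenone; 2 prenyl bromide (1-bromo-3-methylbut-2-ene)
Product: 3 1-[2-hydroxy-4-(3-methylbut-2-enyloxy)phenyl]ethanone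
Conditions: K2CO3 (1.1 equiv), 2 (1.05 equiv), acetone, reflux, 5 h
Reagents that add atoms: prenyl bromide (compound 2), CC(C)=CCBr
Why: Williamson ether synthesis (SN2), in which the free and more acidic 4-OH reacts while the 2-OH is held in a hydrogen bond to the acetyl C=O, so a weak base and one equivalent of 2 give the 4-O-monoether; no stereocentre is formed.

**Step 2**
Reactants: 4 methyl 4-hydroxybenzoate; 2 prenyl bromide
Product: 6 4-(3-methylbut-2-enyloxy)benzoic acid, via methyl 4-(3-methylbut-2-enyloxy)benzoate 5 (not isolated)
Conditions: K2CO3, 2 (1.1 equiv), acetone, reflux; filter, concentrate; NaOH (3 equiv), MeOH–H2O 3:1, 50 °C; 1 M HCl, 0 °C, pH 3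
Reagents that add atoms: prenyl bromide (compound 2), CC(C)=CCBr; sodium hydroxide, [Na+].[OH-] (supplies the carboxyl OH oxygen)
Why: Williamson ether synthesis followed by ester saponification, in which the methyl ester keeps the carboxyl group from consuming 2 and the prenyl ether tolerates hydroxide and brief cold dilute acid; no stereocentre is formed.

**Step 3**
Reactants: 3 1-[2-hydroxy-4-(3-methylbut-2-enyloxy)phenyl]ethanone; 6 4-(3-methylbut-2-enyloxy)benzoic acid
Product: 8 1-[2-hydroxy-4-(3-methylbut-2-enyloxy)phenyl]-3-[4-(3-methylbut-2-enyloxy)phenyl]propane-1,3-dione, via aryl ester 7 (not isolated)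
Conditions: 6 (1.1 equiv), DIC (1.2 equiv), DMAP (0.2 equiv), THF, rt, 16 h; then KOtBu (4 equiv), 0 °C → rt, 2 h; AcOH quench
Reagents that add atoms: none
Why: Steglich esterification forms the key aryl ester C–O bond at the only free OH of 3, and the Baker–Venkataraman rearrangement (ketone enolate attacks the neighbouring ester through a six-membered transition state) then moves the acyl group from O to C, driven by the doubly deprotonated phenoxide/β-diketonate; the prenyl ethers are base-stable and no stereocentre is formed.

**Step 4**
Reactants: 8 1-[2-hydroxy-4-(3-methylbut-2-enyloxy)phenyl]-3-[4-(3-methylbut-2-enyloxy)phenyl]propane-1,3-dione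
Product: 10 glycyrdione A, via chloroaluminium chelate 9 (not isolated)
Conditions: Me2AlCl (1.05 equiv), CH2Cl2–hexanes 1:1, 0.02 M, −78 → 0 °C (CH4 evolves); then Me2AlCl (3 equiv), −78 → −10 °C; cold 1 M HCl
Reagents that add atoms: dimethylaluminium chloride, C[Al](C)Cl (its Al and Cl stay only in intermediate 9; nothing from it stays in 10)
Why: Proposed new method: a chelate-masked, proton-free double [1,3] O→C prenyl shift, in which the first equivalent of Me2AlCl is consumed by the two acidic OH groups (2 CH4) and locks the 2-oxidoaryl β-diketonate as chelate 9, which damps the nucleophilic central carbon, excludes flavone cyclodehydration and crowds C3 of ring A; further neutral Me2AlCl binds each ether oxygen and heterolysis in the non-polar medium gives an aryloxyaluminate/prenyl cation contact ion pair held together by charge, which collapses through the unhindered CH2 terminus onto the nearest open ortho carbon (C5 of ring A, para to O-2 and the usual site of cationic substitution in resacetophenones; C3' of ring B, where both ortho sites are equivalent), and an Al–Me bond removes the dienone proton as CH4 so that no Brønsted acid builds up to close the o-prenylphenols to chromans; the closest known reaction types are the acid-clay- or Bi(OTf)3-promoted [1,3] shift of simple aryl prenyl ethers, the dialkylaluminium chloride-promoted aromatic Claisen rearrangement and proton-scavenging Me2AlCl ene chemistry; no stereocentre is formed.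

**Compound list**
1 | 1-(2,4-dihydroxyphenyl)ethanone (2,4-dihydroxyacetophenone), achiral | CC(=O)c1ccc(O)cc1O | starting material
2 | 1-bromo-3-methylbut-2-ene (prenyl bromide), achiral | CC(C)=CCBr | starting material
3 | 1-[2-hydroxy-4-(3-methylbut-2-enyloxy)phenyl]ethanone, achiral | CC(=O)c1ccc(OCC=C(C)C)cc1O | intermediate
4 | methyl 4-hydroxybenzoate, achiral | COC(=O)c1ccc(O)cc1 | starting material
5 | methyl 4-(3-methylbut-2-enyloxy)benzoate, achiral | COC(=O)c1ccc(OCC=C(C)C)cc1 | intermediate
6 | 4-(3-methylbut-2-enyloxy)benzoic acid, achiral | OC(=O)c1ccc(OCC=C(C)C)cc1 | intermediate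
7 | 2-acetyl-5-(3-methylbut-2-enyloxy)phenyl 4-(3-methylbut-2-enyloxy)benzoate, achiral | CC(=O)c1ccc(OCC=C(C)C)cc1OC(=O)c1ccc(OCC=C(C)C)cc1 | intermediate
8 | 1-[2-hydroxy-4-(3-methylbut-2-enyloxy)phenyl]-3-[4-(3-methylbut-2-enyloxy)phenyl]propane-1,3-dione, achiral | CC(C)=CCOc1ccc(cc1)C(=O)CC(=O)c1ccc(OCC=C(C)C)cc1O | intermediate
9 | chloroaluminium chelate of doubly deprotonated 8: ring A phenolate O and the (Z)-enolate O next to ring B are bound to AlCl; the ring A carbonyl O is bound datively (not drawn); idealised monomer | CC(C)=CCOc1ccc(cc1)/C1=C/C(=O)c2ccc(OCC=C(C)C)cc2O[Al](Cl)O1 | intermediate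
10 | glycyrdione A, 1-[2,4-dihydroxy-5-(3-methylbut-2-enyl)phenyl]-3-[4-hydroxy-3-(3-methylbut-2-enyl)phenyl]propane-1,3-dione, achiral | CC(C)=CCc1cc(C(=O)CC(=O)c2cc(CC=C(C)C)c(O)cc2O)ccc1O | target

**Total step count:** 4. **Longest linear sequence:** 3 (step 1 or step 2, then steps 3 and 4).

**Three steps most likely to fail**

*Step 4 (the proposed new step).*
- Risks:
  - The prenyl cation escapes from the ion pair. This would cause loss of isoprene, prenylation of the central carbon, or transfer between molecules.
  - A charge-accelerated [3,3] pathway gives 1,1-dimethylallyl isomers.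
  - Methyl transfers from aluminium to the cation.
  - Some C3 isomer forms on ring A.
  - Ring B is the less nucleophilic partner.
- Fallback: it uses known chemistry only, sets out from 3, 4 and 2, and comes back at 10. Both prenyl groups are placed on carbon at the fragment stage and the phenols are masked as silyl ethers.
  - Ether 3 is rearranged with catalytic Bi(OTf)3 (or an acidic aluminosilicate clay) in CH2Cl2 at 0 °C. This is the known [1,3] shift of simple aryl prenyl ethers, and it gives 1-[2,4-dihydroxy-5-(3-methylbut-2-enyl)phenyl]ethanone F1.
  - The unchelated 4-OH of that product is silylated (TBSCl, imidazole, DMF) to give 1-[4-(tert-butyldimethylsilyloxy)-2-hydroxy-5-(3-methylbut-2-enyl)phenyl]ethanone F2.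
  - The sodium phenoxide of 4 (NaH, toluene) is alkylated at the ortho carbon with 2. This is classical phenoxide C-alkylation in a non-polar solvent, and it gives methyl 4-hydroxy-3-(3-methylbut-2-enyl)benzoate F3.
  - Silylation in the same way gives methyl 4-(tert-butyldimethylsilyloxy)-3-(3-methylbut-2-enyl)benzoate F4.
  - Crossed Claisen condensation of the dianion of the silylated ketone with this ester (LiN(SiMe3)2, 3.2 equiv, THF, −78 °C → reflux) gives 1-[4-(tert-butyldimethylsilyloxy)-2-hydroxy-5-(3-methylbut-2-enyl)phenyl]-3-[4-(tert-butyldimethylsilyloxy)-3-(3-methylbut-2-enyl)phenyl]propane-1,3-dione F5.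
  - nBu4NF buffered with AcOH (THF, 0 °C) then frees 10 without acid, so neither chroman nor flavone can form.

*Step 3.*
- Risks:
  - The hydrogen-bonded phenol acylates slowly, and the N-acylurea forms instead.
  - tert-Butoxide attacks ester 7 before the enolate does.
- Fallback: it sets out from 3 and 5 and comes back at 8. Compound 5 is taken out of step 2 after the alkylation stage. The acyl group is put directly on carbon: the dianion of 3 (LiN(SiMe3)2, 3.2 equiv, THF, −78 °C → reflux) attacks methyl ester 5 in a crossed Claisen condensation. This makes no compound outside the list (F0).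

*Step 1.*
- Risks:
  - Over-alkylation gives the 2,4-bis(ether).
  - C-alkylation of the phenoxide occurs at C3.
- Fallback: it sets out from 1 and comes back at 3. It is a Mitsunobu etherification with 3-methylbut-2-en-1-ol (PPh3, DIAD, THF, 0 °C). The alcohol is activated instead of a halide and no phenoxide is generated. The chelated 2-OH and the ring carbons therefore stay silent and only the 4-OH is etherified. This makes no compound outside the list (F0).

**Further compounds**
F0 | step 1 | none | none
F0 | step 3 | none | none
F1 | step 4 | 1-[2,4-dihydroxy-5-(3-methylbut-2-enyl)phenyl]ethanone | CC(=O)c1cc(CC=C(C)C)c(O)cc1O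
F2 | step 4 | 1-[4-(tert-butyldimethylsilyloxy)-2-hydroxy-5-(3-methylbut-2-enyl)phenyl]ethanone | CC(=O)c1cc(CC=C(C)C)c(O[Si](C)(C)C(C)(C)C)cc1O
F3 | step 4 | methyl 4-hydroxy-3-(3-methylbut-2-enyl)benzoate | COC(=O)c1ccc(O)c(CC=C(C)C)c1
F4 | step 4 | methyl 4-(tert-butyldimethylsilyloxy)-3-(3-methylbut-2-enyl)benzoate | COC(=O)c1ccc(O[Si](C)(C)C(C)(C)C)c(CC=C(C)C)c1
F5 | step 4 | 1-[4-(tert-butyldimethylsilyloxy)-2-hydroxy-5-(3-methylbut-2-enyl)phenyl]-3-[4-(tert-butyldimethylsilyloxy)-3-(3-methylbut-2-enyl)phenyl]propane-1,3-dione | CC(C)=CCc1cc(C(=O)CC(=O)c2cc(CC=C(C)C)c(O[Si](C)(C)C(C)(C)C)cc2O)ccc1O[Si](C)(C)C(C)(C)C
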